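## Retrosynthetic overview

1. Labels: ring A is the guaiacyl ring. Ring B is the dihydrofuran O1–C2–C3, fused to arene ring C (C3a–C7a). Ring D is the dihydrofuran O1'–C2'–C3', fused to arene ring E (C3a'–C7a'). The plan rests on the C2'–C3' bond of ring D: C2' is a benzylic ether carbon (bonded to O1' and to C5 of ring C), C3' is the α-carbon of an arylacetic ester on C3a' of ring E, and the path C3'–C3a'–C7a'–O1'–C2' makes them 1,5, the spacing at which a metal carbenoid inserts into a C–H bond.
2. Target 26 ⇐ (desilylation, Suzuki–Miyaura coupling at C5'–Br, ester reduction, C3' epimerisation) ⇐ cis ring D ester 21 ⇐ (carbenoid C–H insertion forming C2'–C3') ⇐ diazo ester 20.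
3. 20 ⇐ (diazo transfer, Mitsunobu etherification O1'–CH2) ⇐ ring A/B/C benzylic alcohol 18 + phenol ester 5.
4. 18 ⇐ (C5–Br to CH2OH, ester to CH2OTBS, C3 epimerisation) ⇐ cis ring B ester 11 ⇐ the same insertion on diazo ester 10 ⇐ vanillin-derived alcohol 8 + the same phenol ester 5, which comes from 5-bromo-2-hydroxy-3-methoxybenzaldehyde 1.
5. Ring order: arenes A, C and E are bought. Ring B is closed first (step 8) and ring D second (step 16).

Key step: step 16

Assumption: Rh2(S-PTTL)4 is taken to give the R configuration at the benzylic carbon (C2 in step 8, C2' in step 16), as with simpler 2-(benzyloxy)phenyl diazoacetates, and the (R)-lactamide in the fallback to step 16, paired with the matched Rh2(DOSP)4 enantiomer, is taken to act in the same sense; if either sense proved opposite, the mirror-image PTTL ligand or auxiliary (the latter with its own matched catalyst) would be used with nothing else changed.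

## Route

Step 1
Reactants: 1 5-bromo-2-hydroxy-3-methoxybenzaldehyde
Product: 2 5-bromo-3-methoxy-2-(methoxymethoxy)benzaldehyde
Conditions: MOMCl, i-Pr2NEt, CH2Cl2, 0 °C to rt
Reagents that add atoms: chloromethyl methyl ether (MOMCl), COCCl
Why: Williamson-type O-alkylation of the acidic salicylaldehyde phenol masks it as a base-stable acetal that tolerates the strong base of step 2 and is removed by the acid of step 3 without an extra operation.

Step 2
Reactants: 2 5-bromo-3-methoxy-2-(methoxymethoxy)benzaldehyde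
Product: 4 2-[5-bromo-3-methoxy-2-(methoxymethoxy)phenyl]acetonitrile, via N-(1-tosylvinyl)formamide 3 (not isolated)
Conditions: TosMIC, t-BuOK, DME, −50 °C; then MeOH, reflux
Reagents that add atoms: tosylmethyl isocyanide (TosMIC), Cc1ccc(cc1)S(=O)(=O)C[N+]#[C-]
Why: Van Leusen reductive cyanation, in which the TosMIC anion adds to the aldehyde, the oxazoline opens to 3, and methanolysis of the formyl group with loss of sulfinate gives the one-carbon-longer nitrile without passing through an ortho-oxygenated benzylic halide.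

Step 3
Reactants: 4 2-[5-bromo-3-methoxy-2-(methoxymethoxy)phenyl]acetonitrile
Product: 5 methyl 2-(5-bromo-2-hydroxy-3-methoxyphenyl)acetate
Conditions: conc. H2SO4, MeOH, H2O (1.5 equiv), reflux
Reagents that add atoms: methanol, CO; water, O
Why: Pinner-type acid alcoholysis of the nitrile gives the methyl ester while the same acid transacetalises the MOM group, and the large excess of methanol keeps the hydroxy ester from closing to the benzofuranone.

Step 4
Reactants: 6 vanillin
Product: 7 3-methoxy-4-(triisopropylsilyloxy)benzaldehyde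
Conditions: TIPSCl, imidazole, DMF, rt
Reagents that add atoms: chlorotriisopropylsilane (TIPSCl), CC(C)[Si](Cl)(C(C)C)C(C)C
Why: Imidazole-promoted phenol silylation, with TIPS chosen over smaller silyl groups because it must outlast DBU (steps 7 and 15) and methoxide (steps 9 and 17), since a free para-phenoxide could open ring B at C2–O1 through a quinone methide.

Step 5
Reactants: 7 3-methoxy-4-(triisopropylsilyloxy)benzaldehyde
Product: 8 [3-methoxy-4-(triisopropylsilyloxy)phenyl]methanol
Conditions: NaBH4, MeOH/THF, 0 °C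
Reagents that add atoms: none
Why: Chemoselective borohydride reduction of the aldehyde, which leaves the hindered aryl silyl ether untouched at 0 °C.

Step 6
Reactants: 5 methyl 2-(5-bromo-2-hydroxy-3-methoxyphenyl)acetate; 8 [3-methoxy-4-(triisopropylsilyloxy)phenyl]methanol
Product: 9 methyl 2-[5-bromo-3-methoxy-2-{[3-methoxy-4-(triisopropylsilyloxy)phenyl]methoxy}phenyl]acetate
Conditions: PPh3, DIAD, THF, 0 °C to rt
Reagents that add atoms: none
Why: Mitsunobu etherification, in which phenol 5 protonates the betaine and displaces the oxyphosphonium of the primary benzylic alcohol under neutral conditions, so that neither a labile para-silyloxybenzyl halide nor a carbonate base that would attack the aryl silyl ether is needed.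

Step 7
Reactants: 9 methyl 2-[5-bromo-3-methoxy-2-{[3-methoxy-4-(triisopropylsilyloxy)phenyl]methoxy}phenyl]acetate
Product: 10 methyl 2-[5-bromo-3-methoxy-2-{[3-methoxy-4-(triisopropylsilyloxy)phenyl]methoxy}phenyl]-2-diazoacetate
Conditions: p-ABSA, DBU, dry MeCN, 0 °C to rt
Reagents that add atoms: 4-acetamidobenzenesulfonyl azide (p-ABSA), CC(=O)Nc1ccc(cc1)S(=O)(=O)N=[N+]=[N-]
Why: Regitz diazo transfer, in which DBU enolises the arylacetate, the α-carbon attacks the terminal nitrogen of the sulfonyl azide, and collapse of the triazene leaves the donor/acceptor diazo ester.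

Step 8
Reactants: 10 methyl 2-[5-bromo-3-methoxy-2-{[3-methoxy-4-(triisopropylsilyloxy)phenyl]methoxy}phenyl]-2-diazoacetate
Product: 11 methyl (2R,3S)-5-bromo-7-methoxy-2-[3-methoxy-4-(triisopropylsilyloxy)phenyl]-2,3-dihydro-1-benzofuran-3-carboxylate (cis)
Conditions: Rh2(S-PTTL)4 (dirhodium tetrakis[N-phthaloyl-(S)-tert-leucinate], 1–2 mol%), toluene, 4 Å MS, −60 °C, slow addition of 10
Reagents that add atoms: none
Why: Enantioselective intramolecular 1,5 C–H insertion of a dirhodium donor/acceptor carbenoid into the benzylic ether CH2, a known route to cis-2-aryl-2,3-dihydrobenzofuran-3-carboxylates, in which the chiral carboxylate ligands select one of the two enantiotopic hydrogens and so fix C2 as R, and the compact transition state places ring A and the ester on the same face (3S).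

Step 9
Reactants: 11 methyl (2R,3S)-5-bromo-7-methoxy-2-[3-methoxy-4-(triisopropylsilyloxy)phenyl]-2,3-dihydro-1-benzofuran-3-carboxylate
Product: 12 methyl (2R,3R)-5-bromo-7-methoxy-2-[3-methoxy-4-(triisopropylsilyloxy)phenyl]-2,3-dihydro-1-benzofuran-3-carboxylate (trans)
Conditions: NaOMe (0.2 equiv), MeOH/THF, 0 °C to rt; AcOH quench
Reagents that add atoms: none
Why: Base-mediated epimerisation through the ester enolate moves the ester to the less crowded trans face (3R), while C2 holds because expulsion of O1 from the enolate would be the reverse of a 5-endo-trig closure, the C2–O1 bond lying close to the nodal plane of the enolate π system.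

Step 10
Reactants: 12 methyl (2R,3R)-5-bromo-7-methoxy-2-[3-methoxy-4-(triisopropylsilyloxy)phenyl]-2,3-dihydro-1-benzofuran-3-carboxylate
Product: 13 [(2R,3S)-5-bromo-7-methoxy-2-[3-methoxy-4-(triisopropylsilyloxy)phenyl]-2,3-dihydro-1-benzofuran-3-yl]methanol (trans)
Conditions: LiAlH4, THF, 0 °C; aqueous NaOH work-up
Reagents that add atoms: none
Why: Hydride reduction of the ester to the primary alcohol spares the aryl bromide and the aryl silyl ether at 0 °C and removes the acidity of C3–H, so that C3 (now S through a change of priorities only) can no longer epimerise.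

Step 11
Reactants: 13 [(2R,3S)-5-bromo-7-methoxy-2-[3-methoxy-4-(triisopropylsilyloxy)phenyl]-2,3-dihydro-1-benzofuran-3-yl]methanol
Product: 14 (2R,3S)-5-bromo-3-[(tert-butyldimethylsilyloxy)methyl]-7-methoxy-2-[3-methoxy-4-(triisopropylsilyloxy)phenyl]-2,3-dihydro-1-benzofuran
Conditions: TBSCl, imidazole, DMF, rt
Reagents that add atoms: tert-butyldimethylsilyl chloride (TBSCl), CC(C)(C)[Si](C)(C)Cl
Why: Standard silylation of the only free hydroxyl gives an ether that is stable to organolithium, Mitsunobu, DBU, carbenoid, methoxide and hydride conditions and falls to fluoride at the end.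

Step 12
Reactants: 14 (2R,3S)-5-bromo-3-[(tert-butyldimethylsilyloxy)methyl]-7-methoxy-2-[3-methoxy-4-(triisopropylsilyloxy)phenyl]-2,3-dihydro-1-benzofuran
Product: 17 (2R,3S)-3-[(tert-butyldimethylsilyloxy)methyl]-7-methoxy-2-[3-methoxy-4-(triisopropylsilyloxy)phenyl]-2,3-dihydro-1-benzofuran-5-carbaldehyde, via aryllithium 15 (not isolated), via lithium hemiaminal alkoxide 16 (not isolated)
Conditions: n-BuLi, THF, −78 °C; DMF, −78 °C to 0 °C; H2O
Reagents that add atoms: N,N-dimethylformamide (DMF), CN(C)C=O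
Why: Bromine–lithium exchange is faster at −78 °C than any deprotonation, and Bouveault-type formylation of 15 with DMF stops at alkoxide 16, which collapses to the aldehyde only on quench.

Step 13
Reactants: 17 (2R,3S)-3-[(tert-butyldimethylsilyloxy)methyl]-7-methoxy-2-[3-methoxy-4-(triisopropylsilyloxy)phenyl]-2,3-dihydro-1-benzofuran-5-carbaldehyde
Product: 18 [(2R,3S)-3-[(tert-butyldimethylsilyloxy)methyl]-7-methoxy-2-[3-methoxy-4-(triisopropylsilyloxy)phenyl]-2,3-dihydro-1-benzofuran-5-yl]methanol
Conditions: NaBH4, MeOH/THF, 0 °C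
Reagents that add atoms: none
Why: Borohydride reduction of the aryl aldehyde gives the ring C benzylic alcohol and touches neither silyl ether.

Step 14
Reactants: 18 [(2R,3S)-3-[(tert-butyldimethylsilyloxy)methyl]-7-methoxy-2-[3-methoxy-4-(triisopropylsilyloxy)phenyl]-2,3-dihydro-1-benzofuran-5-yl]methanol; 5 methyl 2-(5-bromo-2-hydroxy-3-methoxyphenyl)acetate
Product: 19 methyl 2-[5-bromo-3-methoxy-2-({(2R,3S)-3-[(tert-butyldimethylsilyloxy)methyl]-7-methoxy-2-[3-methoxy-4-(triisopropylsilyloxy)phenyl]-2,3-dihydro-1-benzofuran-5-yl}methoxy)phenyl]acetate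
Conditions: PPh3, DIAD, THF, 0 °C to rt
Reagents that add atoms: none
Why: A second Mitsunobu etherification joins the fragments at O1'–CH2 directly from the alcohol, which avoids the para-alkoxybenzyl bromide of ring C (prone to ionisation) and any carbonate base.

Step 15
Reactants: 19 methyl 2-[5-bromo-3-methoxy-2-({(2R,3S)-3-[(tert-butyldimethylsilyloxy)methyl]-7-methoxy-2-[3-methoxy-4-(triisopropylsilyloxy)phenyl]-2,3-dihydro-1-benzofuran-5-yl}methoxy)phenyl]acetate
Product: 20 methyl 2-[5-bromo-3-methoxy-2-({(2R,3S)-3-[(tert-butyldimethylsilyloxy)methyl]-7-methoxy-2-[3-methoxy-4-(triisopropylsilyloxy)phenyl]-2,3-dihydro-1-benzofuran-5-yl}methoxy)phenyl]-2-diazoacetate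
Conditions: p-ABSA, DBU, dry MeCN, 0 °C to rt
Reagents that add atoms: 4-acetamidobenzenesulfonyl azide (p-ABSA), CC(=O)Nc1ccc(cc1)S(=O)(=O)N=[N+]=[N-]
Why: Regitz diazo transfer as in step 7, the arylacetate CH2 being the only position acidic enough for DBU and the anhydrous medium protecting the aryl silyl ether.

Step 16
Reactants: 20 methyl 2-[5-bromo-3-methoxy-2-({(2R,3S)-3-[(tert-butyldimethylsilyloxy)methyl]-7-methoxy-2-[3-methoxy-4-(triisopropylsilyloxy)phenyl]-2,3-dihydro-1-benzofuran-5-yl}methoxy)phenyl]-2-diazoacetate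
Product: 21 methyl (2R,3S)-5-bromo-2-{(2R,3S)-3-[(tert-butyldimethylsilyloxy)methyl]-7-methoxy-2-[3-methoxy-4-(triisopropylsilyloxy)phenyl]-2,3-dihydro-1-benzofuran-5-yl}-7-methoxy-2,3-dihydro-1-benzofuran-3-carboxylate (ring D cis, 2'R,3'S)
Conditions: Rh2(S-PTTL)4 (2 mol%), toluene, 4 Å MS, −60 °C, slow addition of 20
Reagents that add atoms: none
Why: The diazo carbon of 20 binds to an axial site of Rh2(S-PTTL)4, N2 leaves, and the electrophilic carbenoid at C3' (ring E as donor, CO2Me as acceptor) attacks one C–H bond of the O1'–CH2–ring C group in a single step, the hydrogen moving to C3' with hydride character slightly ahead of C2'–C3' bond formation, after which the catalyst is released. The closest known reaction is the dirhodium tetracarboxylate-catalysed intramolecular insertion of methyl 2-(benzyloxy)phenyl diazoacetates that gives cis-2-aryl-2,3-dihydrobenzofuran-3-carboxylates, already used in step 8. Ring D closes as a five-membered ring by 1,5 insertion along C3'–C3a'–C7a'–O1'–C2', the only ring size for which a C–H bond lies within reach of the carbenoid. C2' is set by the catalyst, whose four phthalimido groups leave one open face on the carbenoid and so admit only one of the two benzylic hydrogens (taken as the one leading to 2'R), and C3' is set by the geometry of that transition state, in which ring C turns away from the ligand wall and ends on the same face as the ester (3'S, cis), to be corrected in step 17. The step needs site selectivity over the methoxy, silyloxymethyl and ring B C2–H bonds, over addition to the electron-rich arenes and over carbene dimerisation: the benzylic CH2 alone is 1,5-placed and is activated by O1' and by the para oxygen O1 of ring C, which carry the positive charge building on C2', the donor/acceptor carbenoid is tame enough to ignore silyl ethers and the aryl bromide, and slow addition to the dry catalyst solution keeps the diazo concentration low. As 20 is already enantioenriched, a wrong-face insertion gives a diastereomer and not the enantiomer, so it can be removed by chromatography and the enantiomeric purity of the main product should rise.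

Step 17
Reactants: 21 ring D cis ester (2'R,3'S)
Product: 22 methyl (2R,3R)-5-bromo-2-{(2R,3S)-3-[(tert-butyldimethylsilyloxy)methyl]-7-methoxy-2-[3-methoxy-4-(triisopropylsilyloxy)phenyl]-2,3-dihydro-1-benzofuran-5-yl}-7-methoxy-2,3-dihydro-1-benzofuran-3-carboxylate (ring D trans, 2'R,3'R)
Conditions: NaOMe (0.2 equiv), MeOH/THF, 0 °C to rt; AcOH quench
Reagents that add atoms: none
Why: Enolate-mediated epimerisation as in step 9 turns C3' to the favoured trans arrangement, C2' being held by the poor overlap of C2'–O1' with the enolate and ring B having no acidic C–H left.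

Step 18
Reactants: 22 ring D trans ester (2'R,3'R)
Product: 23 [(2R,3S)-5-bromo-2-{(2R,3S)-3-[(tert-butyldimethylsilyloxy)methyl]-7-methoxy-2-[3-methoxy-4-(triisopropylsilyloxy)phenyl]-2,3-dihydro-1-benzofuran-5-yl}-7-methoxy-2,3-dihydro-1-benzofuran-3-yl]methanol (2'R,3'S)
Conditions: LiAlH4, THF, 0 °C; aqueous NaOH work-up
Reagents that add atoms: none
Why: Hydride reduction of the ester ahead of the cross-coupling locks C3' and removes the one group that aqueous base could hydrolyse or epimerise in step 19, and it keeps LiAlH4 away from the cinnamyl system.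

Step 19
Reactants: 23 ring D alcohol bromide; 24 (E)-3-(tert-butyldimethylsilyloxy)prop-1-enylboronic acid pinacol ester
Product: 25 [(2R,3S)-5-[(E)-3-(tert-butyldimethylsilyloxy)prop-1-enyl]-2-{(2R,3S)-3-[(tert-butyldimethylsilyloxy)methyl]-7-methoxy-2-[3-methoxy-4-(triisopropylsilyloxy)phenyl]-2,3-dihydro-1-benzofuran-5-yl}-7-methoxy-2,3-dihydro-1-benzofuran-3-yl]methanol
Conditions: Pd(OAc)2 (5 mol%), SPhos (10 mol%), K3PO4, toluene/H2O, 60 °C
Reagents that add atoms: none
Why: Suzuki–Miyaura coupling, in which the electron-rich biarylphosphine lets zerovalent palladium add to the electron-rich C5'–Br bond and transmetalation and reductive elimination keep the E geometry of the alkenylboronate, the free primary alcohol being a spectator.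

Step 20
Reactants: 25 tris-silyl ether
Product: 26 4-[(2R,3S)-3-(hydroxymethyl)-5-[(2R,3S)-3-(hydroxymethyl)-5-[(E)-3-hydroxyprop-1-enyl]-7-methoxy-2,3-dihydro-1-benzofuran-2-yl]-7-methoxy-2,3-dihydro-1-benzofuran-2-yl]-2-methoxyphenol (target)
Conditions: TBAF, AcOH (equimolar with TBAF), THF, 0 °C to rt
Reagents that add atoms: none
Why: Fluoride-driven cleavage of the aryl TIPS ether and both primary TBS ethers in one operation, the acetic acid buffer keeping the liberated ring A phenol protonated so that ring B is not opened through a quinone methide and the acid-sensitive cinnamyl alcohol never meets strong acid.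

## Compound list

1 | 5-bromo-2-hydroxy-3-methoxybenzaldehyde | COc1cc(Br)cc(C=O)c1O | starting material
2 | 5-bromo-3-methoxy-2-(methoxymethoxy)benzaldehyde | COCOc1c(OC)cc(Br)cc1C=O | intermediate
3 | N-{2-[5-bromo-3-methoxy-2-(methoxymethoxy)phenyl]-1-tosylethenyl}formamide (not isolated) | O=CNC(=Cc1cc(Br)cc(OC)c1OCOC)S(=O)(=O)c1ccc(C)cc1 | intermediate
4 | 2-[5-bromo-3-methoxy-2-(methoxymethoxy)phenyl]acetonitrile | COCOc1c(OC)cc(Br)cc1CC#N | intermediate
5 | methyl 2-(5-bromo-2-hydroxy-3-methoxyphenyl)acetate | COC(=O)Cc1cc(Br)cc(OC)c1O | intermediate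
6 | vanillin | COc1cc(C=O)ccc1O | starting material
7 | 3-methoxy-4-(triisopropylsilyloxy)benzaldehyde | COc1cc(C=O)ccc1O[Si](C(C)C)(C(C)C)C(C)C | intermediate
8 | [3-methoxy-4-(triisopropylsilyloxy)phenyl]methanol | COc1cc(CO)ccc1O[Si](C(C)C)(C(C)C)C(C)C | intermediate
9 | methyl 2-[5-bromo-3-methoxy-2-{[3-methoxy-4-(triisopropylsilyloxy)phenyl]methoxy}phenyl]acetate | COC(=O)Cc1cc(Br)cc(OC)c1OCc1ccc(O[Si](C(C)C)(C(C)C)C(C)C)c(OC)c1 | intermediate
10 | methyl 2-[5-bromo-3-methoxy-2-{[3-methoxy-4-(triisopropylsilyloxy)phenyl]methoxy}phenyl]-2-diazoacetate | COC(=O)C(=[N+]=[N-])c1cc(Br)cc(OC)c1OCc1ccc(O[Si](C(C)C)(C(C)C)C(C)C)c(OC)c1 | intermediate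
11 | methyl (2R,3S)-5-bromo-7-methoxy-2-[3-methoxy-4-(triisopropylsilyloxy)phenyl]-2,3-dihydro-1-benzofuran-3-carboxylate (cis) | COc1cc([C@@H]2Oc3c(OC)cc(Br)cc3[C@@H]2C(=O)OC)ccc1O[Si](C(C)C)(C(C)C)C(C)C | intermediate
12 | methyl (2R,3R)-5-bromo-7-methoxy-2-[3-methoxy-4-(triisopropylsilyloxy)phenyl]-2,3-dihydro-1-benzofuran-3-carboxylate (trans) | COc1cc([C@@H]2Oc3c(OC)cc(Br)cc3[C@H]2C(=O)OC)ccc1O[Si](C(C)C)(C(C)C)C(C)C | intermediate
13 | [(2R,3S)-5-bromo-7-methoxy-2-[3-methoxy-4-(triisopropylsilyloxy)phenyl]-2,3-dihydro-1-benzofuran-3-yl]methanol | COc1cc([C@@H]2Oc3c(OC)cc(Br)cc3[C@H]2CO)ccc1O[Si](C(C)C)(C(C)C)C(C)C | intermediate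
14 | (2R,3S)-5-bromo-3-[(tert-butyldimethylsilyloxy)methyl]-7-methoxy-2-[3-methoxy-4-(triisopropylsilyloxy)phenyl]-2,3-dihydro-1-benzofuran | COc1cc([C@@H]2Oc3c(OC)cc(Br)cc3[C@H]2CO[Si](C)(C)C(C)(C)C)ccc1O[Si](C(C)C)(C(C)C)C(C)C | intermediate
15 | C5 aryllithium from 14 (not isolated) | COc1cc([C@@H]2Oc3c(OC)cc([Li])cc3[C@H]2CO[Si](C)(C)C(C)(C)C)ccc1O[Si](C(C)C)(C(C)C)C(C)C | intermediate
16 | lithium hemiaminal alkoxide from 15 and DMF (not isolated) | COc1cc([C@@H]2Oc3c(OC)cc(C([O-])N(C)C)cc3[C@H]2CO[Si](C)(C)C(C)(C)C)ccc1O[Si](C(C)C)(C(C)C)C(C)C.[Li+] | intermediate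
17 | (2R,3S)-3-[(tert-butyldimethylsilyloxy)methyl]-7-methoxy-2-[3-methoxy-4-(triisopropylsilyloxy)phenyl]-2,3-dihydro-1-benzofuran-5-carbaldehyde | COc1cc([C@@H]2Oc3c(OC)cc(C=O)cc3[C@H]2CO[Si](C)(C)C(C)(C)C)ccc1O[Si](C(C)C)(C(C)C)C(C)C | intermediate
18 | [(2R,3S)-3-[(tert-butyldimethylsilyloxy)methyl]-7-methoxy-2-[3-methoxy-4-(triisopropylsilyloxy)phenyl]-2,3-dihydro-1-benzofuran-5-yl]methanol | COc1cc([C@@H]2Oc3c(OC)cc(CO)cc3[C@H]2CO[Si](C)(C)C(C)(C)C)ccc1O[Si](C(C)C)(C(C)C)C(C)C | intermediate
19 | ring E arylacetate O-benzylated by the ring A/B/C unit | COc1cc([C@@H]2Oc3c(OC)cc(COc4c(OC)cc(Br)cc4CC(=O)OC)cc3[C@H]2CO[Si](C)(C)C(C)(C)C)ccc1O[Si](C(C)C)(C(C)C)C(C)C | intermediate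
20 | ring E aryldiazoacetate O-benzylated by the ring A/B/C unit (key precursor) | COc1cc([C@@H]2Oc3c(OC)cc(COc4c(OC)cc(Br)cc4C(=[N+]=[N-])C(=O)OC)cc3[C@H]2CO[Si](C)(C)C(C)(C)C)ccc1O[Si](C(C)C)(C(C)C)C(C)C | intermediate
21 | ring D cis methyl ester, 2R,3S,2'R,3'S, C5' bromide (key product) | COc1cc([C@@H]2Oc3c(OC)cc([C@@H]4Oc5c(OC)cc(Br)cc5[C@@H]4C(=O)OC)cc3[C@H]2CO[Si](C)(C)C(C)(C)C)ccc1O[Si](C(C)C)(C(C)C)C(C)C | intermediate
22 | ring D trans methyl ester, 2R,3S,2'R,3'R | COc1cc([C@@H]2Oc3c(OC)cc([C@@H]4Oc5c(OC)cc(Br)cc5[C@H]4C(=O)OC)cc3[C@H]2CO[Si](C)(C)C(C)(C)C)ccc1O[Si](C(C)C)(C(C)C)C(C)C | intermediate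
23 | ring D trans primary alcohol, 2R,3S,2'R,3'S, C5' bromide | COc1cc([C@@H]2Oc3c(OC)cc([C@@H]4Oc5c(OC)cc(Br)cc5[C@H]4CO)cc3[C@H]2CO[Si](C)(C)C(C)(C)C)ccc1O[Si](C(C)C)(C(C)C)C(C)C | intermediate
24 | (E)-3-(tert-butyldimethylsilyloxy)prop-1-enylboronic acid pinacol ester | CC1(C)OB(/C=C/CO[Si](C)(C)C(C)(C)C)OC1(C)C | starting material
25 | tris-silyl ether of the target (aryl OTIPS, C3 CH2OTBS, allylic OTBS) | COc1cc([C@@H]2Oc3c(OC)cc([C@@H]4Oc5c(OC)cc(/C=C/CO[Si](C)(C)C(C)(C)C)cc5[C@H]4CO)cc3[C@H]2CO[Si](C)(C)C(C)(C)C)ccc1O[Si](C(C)C)(C(C)C)C(C)C | intermediate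
26 | CNP0250921.1, 2R,3S,2'R,3'S | COc1cc([C@@H]2Oc3c(OC)cc([C@@H]4Oc5c(OC)cc(/C=C/CO)cc5[C@H]4CO)cc3[C@H]2CO)ccc1O | target

## Step count and risks

Total step count: 20.
Longest linear sequence: 18 steps (steps 1–3, then 6–20). The vanillin branch (steps 4–5) joins at step 6, and phenol ester 5 is made once and used twice.

**Step 16.**
- What may go wrong: facial selectivity at the benzylic CH2 may be poor, because the flanking C7' methoxy group and the bulky ring A/B/C unit can change how the ether sits in the chiral pocket. Carbene dimerisation may also take over if insertion is slow at low temperature.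
- Fallback: stereocontrol is shared with a covalently bound auxiliary, setting out from 19.
  - Me3SnOH in 1,2-dichloroethane at 80 °C cleaves the methyl ester to the carboxylic acid F1.
  - EDC·HCl and DMAP with (R)-2-hydroxy-1-(pyrrolidin-1-yl)propan-1-one give the (R)-lactamide ester F2.
  - p-ABSA and DBU in MeCN give the lactamide diazo ester F3.
  - Insertion with Rh2(DOSP)4 (dirhodium tetrakis[N-(4-dodecylphenylsulfonyl)prolinate], enantiomer chosen to match the auxiliary) in CH2Cl2 should give the ring D lactamide ester F4. Auxiliary and catalyst act in the same sense, and every stereoisomer is a separable diastereomer.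
  - NaOMe in MeOH then exchanges the auxiliary for methoxide and equilibrates C3', which comes back to the route at 22.

**Step 8.**
- What may go wrong: discrimination between the two enantiotopic benzylic hydrogens may be insufficient, since the bromine and the C7 methoxy group are absent from the simplest substrates of this reaction. The absolute configuration of the whole molecule depends on this step.
- Fallback: resolution through diastereomeric esters, setting out from 13 of insufficient enantiomeric purity.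
  - Esterification with (S)-2-methoxy-2-phenylacetic acid (EDC·HCl, DMAP, CH2Cl2, 0 °C) gives the (2R,3S) O-methylmandelate F5 together with the (2S,3R) O-methylmandelate F6.
  - The two are separated by chromatography or crystallisation.
  - LiAlH4 in THF at 0 °C releases the alcohol from F5, which comes back to the route at 13 as a single enantiomer.

**Step 9.**
- What may go wrong: methoxide may remove the phenolic silyl group, after which the para-phenoxide can open ring B at C2–O1 through a quinone methide. While C3 is still epimerisable, this would erode the enantiomeric purity. Equilibration may also stay incomplete under the mild conditions.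
- Fallback: epimerisation at the aldehyde oxidation level under an amine base, setting out from 11.
  - LiAlH4 in THF at 0 °C gives the cis alcohol F7.
  - Dess–Martin oxidation (NaHCO3, CH2Cl2) gives the cis aldehyde F8.
  - Catalytic DBU in CH2Cl2 at rt turns it into the trans aldehyde F9.
  - NaBH4 in MeOH at 0 °C comes back to the route at 13.

## Further compounds

F1 | step 16 | 2-[5-bromo-3-methoxy-2-({ring A/B/C unit of 19}methoxy)phenyl]acetic acid | COc1cc([C@@H]2Oc3c(OC)cc(COc4c(OC)cc(Br)cc4CC(=O)O)cc3[C@H]2CO[Si](C)(C)C(C)(C)C)ccc1O[Si](C(C)C)(C(C)C)C(C)C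
F2 | step 16 | (R)-1-oxo-1-(pyrrolidin-1-yl)propan-2-yl ester of F1 | COc1cc([C@@H]2Oc3c(OC)cc(COc4c(OC)cc(Br)cc4CC(=O)O[C@H](C)C(=O)N5CCCC5)cc3[C@H]2CO[Si](C)(C)C(C)(C)C)ccc1O[Si](C(C)C)(C(C)C)C(C)C
F3 | step 16 | α-diazo derivative of F2 | COc1cc([C@@H]2Oc3c(OC)cc(COc4c(OC)cc(Br)cc4C(=[N+]=[N-])C(=O)O[C@H](C)C(=O)N5CCCC5)cc3[C@H]2CO[Si](C)(C)C(C)(C)C)ccc1O[Si](C(C)C)(C(C)C)C(C)C
F4 | step 16 | ring D trans (2'R,3'R) lactamide ester | COc1cc([C@@H]2Oc3c(OC)cc([C@@H]4Oc5c(OC)cc(Br)cc5[C@H]4C(=O)O[C@H](C)C(=O)N6CCCC6)cc3[C@H]2CO[Si](C)(C)C(C)(C)C)ccc1O[Si](C(C)C)(C(C)C)C(C)C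
F5 | step 8 | (S)-2-methoxy-2-phenylacetate of (2R,3S)-13 | COc1cc([C@@H]2Oc3c(OC)cc(Br)cc3[C@H]2COC(=O)[C@@H](OC)c4ccccc4)ccc1O[Si](C(C)C)(C(C)C)C(C)C
F6 | step 8 | (S)-2-methoxy-2-phenylacetate of the (2S,3R) enantiomer of 13 | COc1cc([C@H]2Oc3c(OC)cc(Br)cc3[C@@H]2COC(=O)[C@@H](OC)c4ccccc4)ccc1O[Si](C(C)C)(C(C)C)C(C)C
F7 | step 9 | [(2R,3R)-5-bromo-7-methoxy-2-[3-methoxy-4-(triisopropylsilyloxy)phenyl]-2,3-dihydro-1-benzofuran-3-yl]methanol (cis) | COc1cc([C@@H]2Oc3c(OC)cc(Br)cc3[C@@H]2CO)ccc1O[Si](C(C)C)(C(C)C)C(C)C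
F8 | step 9 | (2R,3S)-5-bromo-7-methoxy-2-[3-methoxy-4-(triisopropylsilyloxy)phenyl]-2,3-dihydro-1-benzofuran-3-carbaldehyde (cis) | COc1cc([C@@H]2Oc3c(OC)cc(Br)cc3[C@@H]2C=O)ccc1O[Si](C(C)C)(C(C)C)C(C)C
F9 | step 9 | (2R,3R)-5-bromo-7-methoxy-2-[3-methoxy-4-(triisopropylsilyloxy)phenyl]-2,3-dihydro-1-benzofuran-3-carbaldehyde (trans) | COc1cc([C@@H]2Oc3c(OC)cc(Br)cc3[C@H]2C=O)ccc1O[Si](C(C)C)(C(C)C)C(C)C
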